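## Analysis of the target

Compound 25 is a flavonol. Ring A is fused to the pyranone ring C in a 4H-chromen-4-one, with ring B attached at C2 and a hydroxyl group at C3. There is no stereocentre, so every difficulty is regiochemical: 3-OH, 5-OH and 2'-OH must end free, while 7-OMe, 8-OMe and 4'-OMe stay methylated. Ring A is pentasubstituted, with C6–H as the only open position. C4a lies between two oxygen-bearing carbons, C5 and C8a; one must become the ring oxygen O1 and the other the chelated 5-OH, and confusing them gives the 5,6,7-isomer. The finished molecule faces the same danger, because 5-hydroxyflavones with a 7,8-pattern can open and re-close in hot mineral acid (Wessely–Moser). The 2'-OH is a third phenol that could close on the three-carbon bridge and exchange rings A and B. The 3-hydroxy-enone is sensitive to base and air, and late introduction of the C3 oxygen by oxidative chalcone cyclisation is unreliable when the chalcone carries a 6'-alkoxy group, which diverts it towards aurones. The strategy rests on two features. First, C2, C3 and C4 all bear oxygen, so ring C is a cyclodehydrated 2-oxy-1,3-diketone that can be stored as a 4-alkoxyisoxazole. Second, C4 hangs on C4a between two ortho oxygens, so a nitrile oxide built on C4 is shielded on both flanks and does not dimerise.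

## Retrosynthetic reasoning

**25 ⇒ 23 (three O–C bonds of protecting groups).** The last operation should only uncover oxygen. The cuts are the benzyl ethers at 3-O and 2'-O and the methyl ether at 5-O.
- The 5-O-methyl group is the only methyl ether peri to the C4 carbonyl, so a chelating boron halide can find it and leave 7-, 8- and 4'-OMe alone.
- The same Lewis acid removes benzyl.
- Ring A can therefore travel as simple methyl ethers, and the air- and base-sensitive flavonol appears only at the end.

**23 ⇒ 20 (O1–C2 cut; C4=O exchanged for C4–NH2).** Ring C is opened at O1–C2, the bond that forms by itself once a free phenol at C8a faces a carbonyl group at C2.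
- In 20 the C8a oxygen is a MOM acetal and the C2' oxygen a benzyl ether. Aqueous acid frees only the former, which fixes the direction of closure.
- The forward step must remove the acetal, hydrolyse the C4–N function and dehydrate, all in one flask.

**20 ⇒ 19 (N and O reconnected).** Joining the C4 nitrogen to the C2 oxygen turns the enaminone into an aromatic isoxazole.
- The isoxazole holds C2, C3 and C4 at their final oxidation levels.
- Unlike a free 2-oxy-1,3-diketone, it cannot enolise, cleave or cyclise.
- The forward reaction must break N–O without touching O-benzyl. This excludes hydrogenolysis and points to a low-valent metal carbonyl.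

**19 ⇒ 8 + 17 (C3–C4 and the temporary O–C2 bond).** This cut divides the molecule into two halves of similar size, one arene each.
- It follows the natural polarity: C4 is a carbonyl carbon and becomes the electrophilic carbon of nitrile oxide 8; C3 is alpha to the C2 carbonyl and becomes the nucleophilic carbon of enamine 17.
- A Claisen-type acylation across the same bond would need tetrahedral addition to a 2,6-disubstituted benzoyl group. The sp carbon of 8 instead projects out from between its ortho substituents and stays accessible.
- A cut at C4–C4a would revive the regiochemical problem on ring A.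
- A cut at C2–C3 would require an alpha-oxy carbanion next to the hindered ring A ketone.
- The forward step must form one C–C bond and one ring with a single regiochemistry, then aromatise by loss of 16.

**8 ⇒ 7 (two hydrogens added back).** The dipole comes from aldoxime 7 by oxidative dehydrogenation with an iodine-based oxidant that transfers no halogen. The customary chlorination–dehydrochlorination sequence is not used. The lone ring hydrogen (flavone C6–H) lies between two methoxy groups and para to a third oxygen, so it would be chlorinated in competition with the oxime carbon.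

**7 ⇒ 6 ⇒ 5 (C=N, then O–MOM).** The oxime comes from aldehyde 6 by condensation, and the acetal from phenol 5. These two simple steps place the acid-labile group on the oxygen that will become O1.

**5 ⇒ 3 (O–Me reconnected).** Phenol 5 comes from tetramethyl ether 3 by loss of one ortho methyl group under chelation control. The two ortho ethers differ: the one that must go is wedged between the formyl group and a neighbouring methoxy group.

**3 ⇒ 1 (aryl–CHO).** The two free positions of 1 are equivalent, so formylation has no regiochemical choice.

**17 ⇒ 15 + 16 (C–N).** The enamine comes from ketone 15 and amine 16. Ketone 15 has only one enolisable carbon, so only one enamine regioisomer can form.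

**15 ⇒ 12 + 10 (aryl–acyl bond).** Cutting here brings in the CH2OBn carbon at its final oxidation level. It avoids alpha-oxidation of an acetophenone next to an electron-rich ring, where ring halogenation competes. The bromine of 12 fixes the site of acylation.

**12 ⇒ 11 and 10 ⇒ 9.** One O-benzylation and one N-acylation lead back to catalogue compounds.

## Alternatives that were turned down

**Alternative 1:** Ring B is made last. The cuts are C1'–C2' and C5'–C6', which lead to the 2-ethynylchromone A2 and the ketene-acetal diene A3.
- *Forward step:* a (4+2) cycloaddition of the alkyne with the diene. The acetal methoxy group is then eliminated and the silyl group lost, giving A1 with 2'-OH free and 4'-OMe in place.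
- *For it:* the polarity matches, since the nucleophilic CH2 terminus of A3 meets the terminal alkyne carbon, the vinylogous acceptor site of the chromone. The oxygen pattern of ring B is written into the diene. The 2'-phenol is created after ring C is closed, so the direction problem never arises. On that point the plan is at least as good as the chosen one, which needs two orthogonal protecting groups for the same security.
- *Against it:* the alkyne is only weakly activated. Its activation runs through C2=C3, which carries the donor 3-OBn, into a carbonyl already fed by the 5- and 7-methoxy groups. A3 is unlikely to tolerate the long heating such a dienophile needs and may add in an open-chain Mukaiyama–Michael sense. Aromatisation can expel either the methoxy or the silyloxy group, and the second choice leaves a 2'-methyl ether.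
- *Comparison:* the weightiest objection is that A2 already contains rings A and C with all five oxygens. The C3 oxygen and the C5/C8a differentiation are postponed, not solved. A full 3-oxygenated chromone synthesis plus a C2 ethynylation would come first, and the 5-O-methyl ether would still have to be cleaved. The chosen strategy builds C2–C3–C4 at the right oxidation level in the same step that joins two simple arenes.

**Alternative 2:** Ring A is made last. The cuts are C8–C8a and C4a–C5, which lead to the sulfinylpyranone A5 and the tetraoxygenated diene A6.
- *Forward step:* a (4+2) addition across the sulfinyl-bearing double bond of A5. Syn elimination of the sulfinyl group, expulsion of the acetal methoxy group and desilylation then give A4.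
- *For it:* A4 arrives with 5-OH free and 7-OMe and 8-OMe in place. No late demethylation and no differentiation of two ortho ethers are needed. On both points it is stronger than the chosen route, which needs steps 2 and 13 for them.
- *Against it:* a 4-pyranone is a cyclically delocalised, poor dienophile, and in A5 it also carries the donor 3-OBn and an electron-rich aryl group. A6 bears a methoxy group on its reacting terminus, which slows the bond to C8a and makes the s-cis form depend on the alkene geometry, and four oxygen donors make it extremely acid-labile. The adduct has four possible leaving groups (sulfinyl, two different methoxy groups, silyloxy), and aromatisation needs exactly the right two. Loss of the C8 methoxy group would erase the 7,8-pattern.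
- *Comparison:* both partners need multi-step syntheses of their own, so the step count exceeds that of the chosen plan. The chosen plan takes ring A from a commercial tetramethoxybenzene and gives a key step whose only selectivity is a well-polarised regiochemistry.

**Alternative 3:** Ring C is assembled from three components by cutting C4a–C4, C4–C3 and O1–C2. This leads to iodophenol A8, carbon monoxide A10 and arylalkyne A9.
- *Forward step:* zerovalent palladium adds oxidatively to the C–I bond, A10 inserts, the acyl-palladium couples with A9, and the phenol closes 6-endo on the ynone to give A7.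
- *For it:* three bonds and one ring form in a single operation, the reaction type is broadly established, and this is the shortest way to the carbon skeleton. In convergence and step count to the flavone core it beats the chosen route.
- *Against it:* A7 has hydrogen at C3, so a separate C3 oxidation must follow on a crowded, electron-rich flavone. The benzylic CH2 groups and ring A then compete for base or oxidant. The C–I bond of A8 is flanked by two oxygen substituents on a very electron-rich ring, which slows oxidative addition and invites loss of iodine. 5-exo closure to an aurone competes with the 6-endo mode. A8 also needs the same singling-out of one terminal oxygen of the contiguous trio, so nothing is saved on ring A, and the 5-O-methyl ether remains.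
- *Comparison:* the chosen strategy carries the C3 oxygen from the outset, avoids any late oxidation of the assembled flavone and works without a pressurised toxic gas.

Key step: step 10

Assumption: the double-bond geometry of 17 and the relative configuration of 18 are left open, because both are erased when 18 aromatises; 14, 18 and 22 are racemic.

## Route

Step 1
Reactants: 1 1,2,3,5-tetramethoxybenzene
Product: 3 2,3,4,6-tetramethoxybenzaldehyde, via aryl iminium salt 2 (not isolated)
Conditions: POCl3, DMF, 0 → 60 °C; then H2O
Reagents that add atoms: N,N-dimethylformamide CN(C)C=O; water O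
Why: Vilsmeier–Haack formylation. The two free positions of 1 are equivalent and each is activated by two ortho and one para methoxy group, so only one aldehyde can form, and the electron-poor iminium group of 2 stops a second attack. Water hydrolyses 2 to 3.

Step 2
Reactants: 3 2,3,4,6-tetramethoxybenzaldehyde
Product: 5 2-hydroxy-3,4,6-trimethoxybenzaldehyde, via dichloroboron chelate 4 (not isolated)
Conditions: BCl3 (1.05 equiv), CH2Cl2, −78 → 0 °C; then H2O
Reagents that add atoms: none
Why: Chelation-directed ortho-demethylation of an aryl aldehyde with BCl3. Boron bridges the formyl oxygen and an ortho ether oxygen and chloride removes the methyl group; the C2 ether, wedged between CHO and the C3 methoxy group, is twisted out of conjugation and is therefore the more basic and more strained of the two ortho ethers, the pattern familiar from crowded polymethoxyaryl ketones. One equivalent at low temperature should spare the ethers at C3, C4 and C6, and water releases 5 from 4.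

Step 3
Reactants: 5 2-hydroxy-3,4,6-trimethoxybenzaldehyde
Product: 6 2-(methoxymethoxy)-3,4,6-trimethoxybenzaldehyde
Conditions: MOMCl, i-Pr2NEt, CH2Cl2, 0 → 40 °C
Reagents that add atoms: chloromethyl methyl ether COCCl
Why: O-Alkylation of a phenol to its MOM acetal. The chelated, flanked phenol reacts slowly, hence the reactive chloride in excess and gentle warming, while the aldehyde and methyl ethers are inert. MOM is chosen because aqueous acid removes it and leaves benzyl ethers in place.

Step 4
Reactants: 6 2-(methoxymethoxy)-3,4,6-trimethoxybenzaldehyde
Product: 7 (E)-2-(methoxymethoxy)-3,4,6-trimethoxybenzaldehyde oxime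
Conditions: NH2OH·HCl, NaOAc, EtOH–H2O, rt
Reagents that add atoms: hydroxylamine hydrochloride NO.Cl
Why: Oxime condensation, buffered by NaOAc so that the MOM acetal is safe. The two ortho substituents favour the (E)-oxime, with OH turned away from the ring.

Step 5
Reactants: 7 (E)-2-(methoxymethoxy)-3,4,6-trimethoxybenzaldehyde oxime
Product: 8 2-(methoxymethoxy)-3,4,6-trimethoxybenzonitrile oxide
Conditions: PhI(OAc)2, MeOH, 0 °C
Reagents that add atoms: none
Why: Oxidative dehydrogenation of an aldoxime to a nitrile oxide with PhI(OAc)2, by ligand exchange at iodine and loss of PhI and AcOH. No halogen is transferred, so the very electron-rich C5–H, which N-chlorosuccinimide would attack, stays untouched. The ortho OMOM and OMe groups block dimerisation to the furoxan, so 8 should be isolable and can be freed from oxidant before it meets the oxidisable enamine.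

Step 6
Reactants: 9 (benzyloxy)acetyl chloride
Product: 10 2-(benzyloxy)-N-methoxy-N-methylacetamide
Conditions: MeNH(OMe)·HCl, Et3N, CH2Cl2, 0 °C → rt
Reagents that add atoms: N,O-dimethylhydroxylamine hydrochloride CNOC.Cl
Why: N-Acylation of an amine by an acid chloride, giving the Weinreb amide. Et3N frees the amine from its salt and takes up HCl.

Step 7
Reactants: 11 2-bromo-5-methoxyphenol
Product: 12 2-(benzyloxy)-1-bromo-4-methoxybenzene
Conditions: BnBr, K2CO3, DMF, rt
Reagents that add atoms: benzyl bromide BrCc1ccccc1
Why: Williamson etherification of the phenol; no other nucleophilic site is present.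

Step 8
Reactants: 12 2-(benzyloxy)-1-bromo-4-methoxybenzene; 10 2-(benzyloxy)-N-methoxy-N-methylacetamide
Product: 15 2-(benzyloxy)-1-[2-(benzyloxy)-4-methoxyphenyl]ethan-1-one, via aryllithium 13 (not isolated), via lithium hemiaminal 14 (not isolated)
Conditions: n-BuLi, THF, −78 °C; then 10, −78 → 0 °C; then aq. NH4Cl
Reagents that add atoms: none
Why: Bromine–lithium exchange followed by Weinreb ketone synthesis. At −78 °C 13 should not attack its own benzylic CH2, and the chelated adduct 14 holds until the quench, so no tertiary alcohol forms. The acyl position is fixed by the bromine of 11, and the CH2OBn carbon arrives at its final oxidation level.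

Step 9
Reactants: 15 2-(benzyloxy)-1-[2-(benzyloxy)-4-methoxyphenyl]ethan-1-one; 16 morpholine
Product: 17 4-{2-(benzyloxy)-1-[2-(benzyloxy)-4-methoxyphenyl]ethenyl}morpholine (E/Z mixture, used crude after filtration and removal of excess 16 in vacuo)
Conditions: TiCl4 (0.6 equiv), 16 (7 equiv), toluene, 0 °C → rt
Reagents that add atoms: none
Why: TiCl4-mediated enamine synthesis (White–Weingarten), in which TiCl4 activates the carbonyl group and binds the water irreversibly as TiO2. Ketone 15 has a single enolisable carbon, so one regioisomer results. Mixing TiCl4 with the excess amine before the ketone is added tempers its Lewis acidity, so the benzyl ethers should persist.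

Step 10
Reactants: 8 2-(methoxymethoxy)-3,4,6-trimethoxybenzonitrile oxide; 17 4-{2-(benzyloxy)-1-[2-(benzyloxy)-4-methoxyphenyl]ethenyl}morpholine
Product: 19 4-(benzyloxy)-5-[2-(benzyloxy)-4-methoxyphenyl]-3-[2-(methoxymethoxy)-3,4,6-trimethoxyphenyl]-1,2-oxazole, via 5-morpholinoisoxazoline 18 (not isolated)
Conditions: 8 (1 equiv), 17 (1.3 equiv), toluene, rt → 50 °C; then AcOH (3 equiv), 60 °C
Reagents that add atoms: none
Why: 1,3-Dipolar cycloaddition of a nitrile oxide to an enamine followed by deamination, a long-established isoxazole synthesis. The nitrogen lone pair of 17 raises the alkene HOMO and puts its largest coefficient on the CH(OBn) carbon, which bonds to the electrophilic carbon of 8 (flavone C3–C4), while the dipole oxygen ends on the morpholine-bearing carbon (flavone C2). Bond formation should be strongly asynchronous: read stepwise, C–C bond formation gives an iminium oximate that closes 5-exo-trig by attack of the oximate oxygen on the iminium carbon; read concertedly, it is a suprafacial (3+2) addition; both give the five-membered ring of 18. Regiochemistry is the only selectivity needed, and it is secured because the amine donor outweighs the benzyloxy donor on the other alkene carbon and because the shielded dipole carbon meets the alkene CH rather than the fully substituted carbon. The two stereocentres of 18 (C4 and C5) need no control, since both vanish on aromatisation. In 18 only C4 carries hydrogen and only C5 carries a group that can leave with donor assistance, so AcOH should induce loss of 16 through a cation stabilised by the ring oxygen and the 2,4-dioxygenated aryl group, and benzyl alcohol cannot be eliminated. The two ortho oxygens of 8 suppress furoxan formation, so a slow reaction with a trisubstituted alkene can be allowed to run its course. Acid is withheld until 8 is consumed so that liberated 16 cannot add to the dipole, and MOM and benzyl ethers are inert to AcOH.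

Step 11
Reactants: 19 4-(benzyloxy)-5-[2-(benzyloxy)-4-methoxyphenyl]-3-[2-(methoxymethoxy)-3,4,6-trimethoxyphenyl]-1,2-oxazole
Product: 20 (2E)-3-amino-2-(benzyloxy)-1-[2-(benzyloxy)-4-methoxyphenyl]-3-[2-(methoxymethoxy)-3,4,6-trimethoxyphenyl]prop-2-en-1-one
Conditions: Mo(CO)6, MeCN–H2O, 80 °C
Reagents that add atoms: none
Why: Reductive N–O cleavage of an isoxazole with Mo(CO)6 in wet acetonitrile: the ring nitrogen binds molybdenum, the weak N–O bond breaks and water supplies the two hydrogens. The neutral medium keeps the MOM and benzyl groups, whereas hydrogenolysis would remove benzyl and with it the control over the direction of closure. NH2 and C=O stay cis and hydrogen-bonded as in the ring, which corresponds to the (E) descriptor because OBn outranks the acyl carbon.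

Step 12
Reactants: 20 (2E)-3-amino-2-(benzyloxy)-1-[2-(benzyloxy)-4-methoxyphenyl]-3-[2-(methoxymethoxy)-3,4,6-trimethoxyphenyl]prop-2-en-1-one
Product: 23 3-(benzyloxy)-2-[2-(benzyloxy)-4-methoxyphenyl]-5,7,8-trimethoxy-4H-chromen-4-one, via phenolic enaminone 21 (not isolated), via 2-benzyloxy-1,3-diketone 22 (not isolated)
Conditions: 3 M aq. HCl, THF, 60 °C
Reagents that add atoms: water O
Why: Acetal cleavage, enaminone hydrolysis and cyclodehydration in aqueous acid, the established way from beta-amino enones of 3-(2-hydroxyaryl)isoxazoles to flavones; if ring closure precedes hydrolysis, nitrogen leaves C4 afterwards with the same result. Only the C8a phenol is free, so it alone adds 6-exo-trig to the ring B carbonyl, and loss of water across C2–C3 gives the pyranone. The benzyl ethers tolerate dilute HCl, and the still methylated 5-oxygen rules out a Wessely–Moser shift.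

Step 13
Reactants: 23 3-(benzyloxy)-2-[2-(benzyloxy)-4-methoxyphenyl]-5,7,8-trimethoxy-4H-chromen-4-one
Product: 25 3,5-dihydroxy-2-(2-hydroxy-4-methoxyphenyl)-7,8-dimethoxy-4H-chromen-4-one (3,5,2'-trihydroxy-7,8,4'-trimethoxyflavone), via 5-O-methyl flavonol 24 (not isolated)
Conditions: BCl3 (6 equiv), C6HMe5 (6 equiv), CH2Cl2, −78 → 0 °C; then H2O
Reagents that add atoms: none
Why: Lewis-acid ether cleavage. BCl3 with pentamethylbenzene as a non-basic cation scavenger removes both benzyl ethers at −78 °C and keeps the benzyl cation off the electron-rich rings, leaving 24 bound to boron. On warming, BCl3 chelated between C4=O and the peri 5-OMe cleaves that ether, while 7-, 8- and 4'-OMe lack a neighbouring carbonyl and should survive at or below 0 °C, and the absence of hot protic acid excludes ring-opening isomerisation.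

## Compound list

1 | 1,2,3,5-tetramethoxybenzene | COc1cc(OC)c(OC)c(OC)c1 | starting material
2 | N,N-dimethyl-1-(2,3,4,6-tetramethoxyphenyl)methaniminium dichlorophosphate | COc1cc(OC)c(C=[N+](C)C)c(OC)c1OC.[O-]P(=O)(Cl)Cl | intermediate (not isolated)
3 | 2,3,4,6-tetramethoxybenzaldehyde | COc1cc(OC)c(C=O)c(OC)c1OC | intermediate
4 | dichloro(2-formyl-3,5,6-trimethoxyphenoxy)borane | COc1cc(OC)c(C=O)c(OB(Cl)Cl)c1OC | intermediate (not isolated)
5 | 2-hydroxy-3,4,6-trimethoxybenzaldehyde | COc1cc(OC)c(C=O)c(O)c1OC | intermediate
6 | 2-(methoxymethoxy)-3,4,6-trimethoxybenzaldehyde | COCOc1c(OC)c(OC)cc(OC)c1C=O | intermediate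
7 | (E)-2-(methoxymethoxy)-3,4,6-trimethoxybenzaldehyde oxime | COCOc1c(OC)c(OC)cc(OC)c1/C=N/O | intermediate
8 | 2-(methoxymethoxy)-3,4,6-trimethoxybenzonitrile oxide | COCOc1c(OC)c(OC)cc(OC)c1C#[N+][O-] | intermediate
9 | (benzyloxy)acetyl chloride | O=C(Cl)COCc1ccccc1 | starting material
10 | 2-(benzyloxy)-N-methoxy-N-methylacetamide | CON(C)C(=O)COCc1ccccc1 | intermediate
11 | 2-bromo-5-methoxyphenol | COc1ccc(Br)c(O)c1 | starting material
12 | 2-(benzyloxy)-1-bromo-4-methoxybenzene | COc1ccc(Br)c(OCc2ccccc2)c1 | intermediate
13 | [2-(benzyloxy)-4-methoxyphenyl]lithium | [Li]c1ccc(OC)cc1OCc1ccccc1 | intermediate (not isolated)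
14 | lithium 2-(benzyloxy)-1-[2-(benzyloxy)-4-methoxyphenyl]-1-[methoxy(methyl)amino]ethan-1-olate (racemic) | COc1ccc(C([O-])(COCc2ccccc2)N(C)OC)c(OCc2ccccc2)c1.[Li+] | intermediate (not isolated)
15 | 2-(benzyloxy)-1-[2-(benzyloxy)-4-methoxyphenyl]ethan-1-one | COc1ccc(C(=O)COCc2ccccc2)c(OCc2ccccc2)c1 | intermediate
16 | morpholine | C1COCCN1 | starting material
17 | 4-{2-(benzyloxy)-1-[2-(benzyloxy)-4-methoxyphenyl]ethenyl}morpholine (E/Z mixture) | COc1ccc(C(=COCc2ccccc2)N2CCOCC2)c(OCc2ccccc2)c1 | intermediate
18 | 4-(benzyloxy)-5-[2-(benzyloxy)-4-methoxyphenyl]-3-[2-(methoxymethoxy)-3,4,6-trimethoxyphenyl]-5-(morpholin-4-yl)-4,5-dihydro-1,2-oxazole (racemic mixture of diastereomers) | COCOc1c(OC)c(OC)cc(OC)c1C1=NOC(N2CCOCC2)(c2ccc(OC)cc2OCc2ccccc2)C1OCc1ccccc1 | intermediate (not isolated)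
19 | 4-(benzyloxy)-5-[2-(benzyloxy)-4-methoxyphenyl]-3-[2-(methoxymethoxy)-3,4,6-trimethoxyphenyl]-1,2-oxazole | COCOc1c(OC)c(OC)cc(OC)c1-c1noc(-c2ccc(OC)cc2OCc2ccccc2)c1OCc1ccccc1 | intermediate
20 | (2E)-3-amino-2-(benzyloxy)-1-[2-(benzyloxy)-4-methoxyphenyl]-3-[2-(methoxymethoxy)-3,4,6-trimethoxyphenyl]prop-2-en-1-one | COCOc1c(OC)c(OC)cc(OC)c1/C(N)=C(\OCc1ccccc1)C(=O)c1ccc(OC)cc1OCc1ccccc1 | intermediate
21 | (2E)-3-amino-2-(benzyloxy)-1-[2-(benzyloxy)-4-methoxyphenyl]-3-(2-hydroxy-3,4,6-trimethoxyphenyl)prop-2-en-1-one | COc1cc(OC)c(/C(N)=C(\OCc2ccccc2)C(=O)c2ccc(OC)cc2OCc2ccccc2)c(O)c1OC | intermediate (not isolated)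
22 | 2-(benzyloxy)-1-[2-(benzyloxy)-4-methoxyphenyl]-3-(2-hydroxy-3,4,6-trimethoxyphenyl)propane-1,3-dione (racemic, enolisable) | COc1ccc(C(=O)C(OCc2ccccc2)C(=O)c2c(O)c(OC)c(OC)cc2OC)c(OCc2ccccc2)c1 | intermediate (not isolated)
23 | 3-(benzyloxy)-2-[2-(benzyloxy)-4-methoxyphenyl]-5,7,8-trimethoxy-4H-chromen-4-one | COc1ccc(-c2oc3c(OC)c(OC)cc(OC)c3c(=O)c2OCc2ccccc2)c(OCc2ccccc2)c1 | intermediate
24 | 3-hydroxy-2-(2-hydroxy-4-methoxyphenyl)-5,7,8-trimethoxy-4H-chromen-4-one | COc1ccc(-c2oc3c(OC)c(OC)cc(OC)c3c(=O)c2O)c(O)c1 | intermediate (not isolated)
25 | 3,5-dihydroxy-2-(2-hydroxy-4-methoxyphenyl)-7,8-dimethoxy-4H-chromen-4-one | COc1ccc(-c2oc3c(OC)c(OC)cc(O)c3c(=O)c2O)c(O)c1 | target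

## Step count and least certain steps

Total step count: 13. Longest linear sequence: 9 steps (steps 1–5 and 10–13).

**Step 10 (key step).**
- *Risk:* the most likely failure is slow bond formation between two crowded partners, a dipole with two ortho substituents and a trisubstituted alkene. A slow reaction leaves time for three losses. Traces of water hydrolyse the enamine. Amine set free by early aromatisation captures the dipole. The dipole rearranges thermally if the temperature is raised to compensate.
- *Fallback:* a much stronger carbon nucleophile replaces the enamine. The fallback sets out from 15 and 8 and returns at 19. Ketone 15 is deprotonated with LiN(SiMe3)2 in THF at −78 °C to lithium (Z)-2-(benzyloxy)-1-[2-(benzyloxy)-4-methoxyphenyl]ethen-1-olate F1. F1 adds through its CH(OBn) carbon to the carbon of 8, a known enolate–nitrile oxide reaction. The resulting oximate closes on the ketone and gives, after the quench, 4-(benzyloxy)-5-[2-(benzyloxy)-4-methoxyphenyl]-3-[2-(methoxymethoxy)-3,4,6-trimethoxyphenyl]-4,5-dihydro-1,2-oxazol-5-ol F2. Warming F2 with AcOH in toluene removes water and gives 19.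

**Step 9.**
- *Risk:* the condensation may stay incomplete, because the carbonyl group is deactivated by an ortho and a para oxygen donor and is hindered. The ortho benzyl ether may be lost by chelation to titanium. The product may hydrolyse during handling.
- *Fallback:* an oxygen-based electron-rich alkene replaces the enamine. The fallback sets out from 15 and returns at 19. TBSOTf and Et3N in CH2Cl2 convert 15 into tert-butyl({2-(benzyloxy)-1-[2-(benzyloxy)-4-methoxyphenyl]ethenyl}oxy)dimethylsilane F3. F3 is heated with 8 in toluene at 80 °C in a known nitrile oxide–silyl enol ether cycloaddition of the same regiochemistry. The product is 4-(benzyloxy)-5-[2-(benzyloxy)-4-methoxyphenyl]-5-[(tert-butyldimethylsilyl)oxy]-3-[2-(methoxymethoxy)-3,4,6-trimethoxyphenyl]-4,5-dihydro-1,2-oxazole F4. AcOH at 60 °C eliminates the silanol from F4 and gives 19.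

**Step 2.**
- *Risk:* the reagent may attack the other ortho ether (C6), or both, because both can chelate to boron and the preference for the crowded ether rests on analogy. An error here would lead to the 5,6,7-series.
- *Fallback:* the outcome is made independent of which ether falls first. The fallback sets out from 3 and returns at 5. Excess AlCl3 in CH2Cl2 at reflux removes both ortho methyl groups and gives 2,6-dihydroxy-3,4-dimethoxybenzaldehyde F5. One equivalent each of MeI and K2CO3 in acetone then alkylates the C6 hydroxyl, whose only ortho neighbour is the formyl group. The flanked C2 hydroxyl stays chelated to the aldehyde and resists a second alkylation, so 5 results.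

**Step 12.**
- *Risk:* the sequence may halt with nitrogen still bound to C4, because that carbon is shielded by the 2,6-disubstituted ring. Forcing hydrolysis with stronger acid or more heat would start to loosen the 2'-O-benzyl ether on its electron-rich ring, and that would open the way to closure in the wrong direction.
- *Fallback:* the acid-demanding acetal cleavage is separated from the closure. The fallback sets out from 19 and returns at 23. Dilute aqueous HCl in THF at 40 °C removes MOM at the isoxazole stage, where nothing can cyclise. This gives 2-{4-(benzyloxy)-5-[2-(benzyloxy)-4-methoxyphenyl]-1,2-oxazol-3-yl}-3,5,6-trimethoxyphenol F6. Mo(CO)6 in wet MeCN converts F6 into 21, which is now isolated. Compound 21 is closed in hot aqueous acetic acid, a medium too weak to touch benzyl ethers, so it can be applied for as long as the hydrolysis needs.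

**Step 13.**
- *Risk:* the 5-O-demethylation may stay incomplete because boron is tied up in the 3-O/4-O chelate. Pushing the reaction risks further demethylation at the crowded 8-OMe. The scavenger may also fail to outrun C-benzylation of C6 or of ring B.
- *Fallback:* the single Lewis-acid operation is split into two orthogonal ones. The fallback sets out from 23, passes through 24 (now isolated) and returns at 25. H2 over Pd/C in EtOAc–MeOH removes both benzyl groups without any carbocation. AlCl3 in MeCN at 40 °C, used in a measured amount, then cleaves only the chelated 5-O-methyl ether. This fallback makes no compound outside the list (entry F0).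

## Further compounds

F1 | step 10 | lithium (Z)-2-(benzyloxy)-1-[2-(benzyloxy)-4-methoxyphenyl]ethen-1-olate | [Li+].[O-]/C(c1ccc(OC)cc1OCc1ccccc1)=C\OCc1ccccc1
F2 | step 10 | 4-(benzyloxy)-5-[2-(benzyloxy)-4-methoxyphenyl]-3-[2-(methoxymethoxy)-3,4,6-trimethoxyphenyl]-4,5-dihydro-1,2-oxazol-5-ol (racemic mixture of diastereomers) | COCOc1c(OC)c(OC)cc(OC)c1C1=NOC(O)(c2ccc(OC)cc2OCc2ccccc2)C1OCc1ccccc1
F3 | step 9 | tert-butyl({2-(benzyloxy)-1-[2-(benzyloxy)-4-methoxyphenyl]ethenyl}oxy)dimethylsilane (E/Z mixture) | COc1ccc(C(O[Si](C)(C)C(C)(C)C)=COCc2ccccc2)c(OCc2ccccc2)c1
F4 | step 9 | 4-(benzyloxy)-5-[2-(benzyloxy)-4-methoxyphenyl]-5-[(tert-butyldimethylsilyl)oxy]-3-[2-(methoxymethoxy)-3,4,6-trimethoxyphenyl]-4,5-dihydro-1,2-oxazole (racemic mixture of diastereomers) | COCOc1c(OC)c(OC)cc(OC)c1C1=NOC(O[Si](C)(C)C(C)(C)C)(c2ccc(OC)cc2OCc2ccccc2)C1OCc1ccccc1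
F5 | step 2 | 2,6-dihydroxy-3,4-dimethoxybenzaldehyde | COc1cc(O)c(C=O)c(O)c1OC
F6 | step 12 | 2-{4-(benzyloxy)-5-[2-(benzyloxy)-4-methoxyphenyl]-1,2-oxazol-3-yl}-3,5,6-trimethoxyphenol | COc1cc(OC)c(-c2noc(-c3ccc(OC)cc3OCc3ccccc3)c2OCc2ccccc2)c(O)c1OC
F0 | step 13 | none | none
A1 | alternative 1 | 3-(benzyloxy)-2-(2-hydroxy-4-methoxyphenyl)-5,7,8-trimethoxy-4H-chromen-4-one | COc1ccc(-c2oc3c(OC)c(OC)cc(OC)c3c(=O)c2OCc2ccccc2)c(O)c1
A2 | alternative 1 | 3-(benzyloxy)-2-ethynyl-5,7,8-trimethoxy-4H-chromen-4-one | C#Cc1oc2c(OC)c(OC)cc(OC)c2c(=O)c1OCc1ccccc1
A3 | alternative 1 | 1,3-dimethoxy-1-(trimethylsilyloxy)buta-1,3-diene | C=C(OC)C=C(OC)O[Si](C)(C)C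
A4 | alternative 2 | 3-(benzyloxy)-2-[2-(benzyloxy)-4-methoxyphenyl]-5-hydroxy-7,8-dimethoxy-4H-chromen-4-one | COc1ccc(-c2oc3c(OC)c(OC)cc(O)c3c(=O)c2OCc2ccccc2)c(OCc2ccccc2)c1
A5 | alternative 2 | 3-(benzyloxy)-2-[2-(benzyloxy)-4-methoxyphenyl]-5-(phenylsulfinyl)-4H-pyran-4-one (racemic at sulfur) | COc1ccc(-c2occ(S(=O)c3ccccc3)c(=O)c2OCc2ccccc2)c(OCc2ccccc2)c1
A6 | alternative 2 | 1,3,4-trimethoxy-1-(trimethylsilyloxy)buta-1,3-diene | COC=C(OC)C=C(OC)O[Si](C)(C)C
A7 | alternative 3 | 2-[2-(benzyloxy)-4-methoxyphenyl]-5,7,8-trimethoxy-4H-chromen-4-one | COc1ccc(-c2cc(=O)c3c(OC)cc(OC)c(OC)c3o2)c(OCc2ccccc2)c1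
A8 | alternative 3 | 2-iodo-3,5,6-trimethoxyphenol | COc1cc(OC)c(I)c(O)c1OC
A9 | alternative 3 | 2-(benzyloxy)-1-ethynyl-4-methoxybenzene | C#Cc1ccc(OC)cc1OCc1ccccc1
A10 | alternative 3 | carbon monoxide | [C-]#[O+]
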